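- Wednesday's: substrate 0.31 M (fed, over 30 s); partner 1 equiv; free catalyst 0.1 mol%; run made earlier
- flask: substrate 0.31 M (fed, over 30 s); partner 1.00 equiv; free catalyst 0.2 mol%; time 15 min

Wednesday's run (percent of the substrate charged)

| time / min | product / % | substrate / % |
|---|---|---|
| 0.333 | 15.8 | 50.3 |
| 0.667 | 31.8 | 67.1 |
| 1.33 | 47.6 | 53.6 |
| 2.50 | 48.9 | 50.3 |
| 5.00 | 50.2 | 51.0 |

(standard deviation of a reading: 0.5 percentage points)

- the state of affairs at 15 min: stopped, and by what, or still going (no working catalyst is left / forward and back rates have come level / the partner has run out first / it is still moving / all of the substrate has reacted)
- amount of product at 15 min, in percent of the substrate charged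

- the reaction counts as stopped when no species that holds the substrate changes by six tenths of a point or more over the second half of the time
- percentages count the whole charge, also what has not yet gone in
- no earlier run changes the charge of free catalyst; that part of a forecast is a guess

At its last reading Wednesday's run held product at 50.2%, about level with the substrate still free at 51.0%, so I kept a ledger of the partner, which was charged mole for mole and never read. I assumed each mole of product took one mole of partner, which made the first entry 50.2%. I booked the other 49.8% as lost by a path needing no catalyst, and I read the stall as the closing of these books, with the partner as limiting reagent.

So I carried one quantity, the split: 1.01 moles of partner reaching product for each mole lost. Product doubled in twice the time while the substrate moved from 50.3% to 67.1%, so I took the catalyst's drain as set by its loading, and that step is a guess. The new flask has twice the loading, so its split came to 2.02, and I expected 66.9% product by 15 min.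

The forecast differed: forward and back rates have come level, with 50.5% product, since “Doubling the catalyst only gets there faster”.

The flask gave 63.6% product, and its state was: the partner has run out first. During the feed the catalyst cycle and the partner's decomposition ran side by side, and at 0.500 min the flask held 43.2% product, with 30.9% of the partner's charge as decomposed reagent and 25.9% of it left. By 15.0 min the flask's partner stood at 0% of its own charge, the substrate at 36.4% and the free catalyst at 100% of theirs, and the books closed on 36.4% of the partner's charge as decomposed reagent, a split of 1.75 against my 2.02.

    partner + free catalyst → catalyst intermediate A (k = 140 M⁻¹ s⁻¹)
    substrate + catalyst intermediate A ⇌ catalyst intermediate B (K = 15.0 M⁻¹, k = 9700 M⁻¹ s⁻¹)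
    catalyst intermediate B → by-product + catalyst intermediate C (k = 30.0 s⁻¹)
    catalyst intermediate C → free catalyst + product (k = 44.0 s⁻¹)
    partner → decomposed reagent (k = 0.0170 s⁻¹)

For the neighbouring flask with 0.05 mol% of free catalyst, all else held, the split gives 0.504 and so 33.5% product. The computed result there was 34.6% product, with 65.4% substrate left.

The data stem from a simulated flask on assumed constants; the scatter is artificial.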